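**Plan**

1. Retrosynthesis: after ester hydrolysis, the side-chain C2'–C3' bond (CH2 to the sp2 CH of the first trisubstituted alkene) is cut to the C14 (E)-alkenyl iodide 19 and the iodoethyl-1,2-dioxane ester 14. In 14 the ring bonds O2–C3 and O1–C6 and the C3–Cα bond are cut back to aldehyde 6 and geraniol.
2. Forward: geraniol → oxetane aldehyde 6 → crotylboration → mesylate 8 → oxetane perhydrolysis (makes O1–C6) → 6-exo-tet peroxide alkylation (makes O2–C3, closes the 1,2-dioxane). Then vinyl → CO2Me and CH2OH → CH2I, Negishi union with 19 (from geranylacetone), saponification.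
3. Stereochemistry: C6 comes from the Sharpless epoxidation and is inverted once in the perhydrolysis. C3 and Cα come from the Brown (Z)-crotylboration, and C3 is inverted once in the ring closure. The alkene geometries come from geranylacetone and syn-carboalumination and are carried with retention.
4. Enabling feature: the two CH2 groups (C1', C2') between ring carbon C6 and the C3'=C4' alkene put the metalated carbon C2' γ to ring oxygen O1, so there is no β-leaving group and no easy path to the O1–O2 bond. C3' is an sp2 CH, so a base-free alkylzinc/alkenyl iodide coupling can join the halves with the 3,6,6-trisubstituted dioxane and its β-peroxy ester already in place.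

Key step: step 14

Assumption (chemistry): the fully alkyl-substituted O1–O2 bond of the 1,2-dioxane is taken to survive zinc dust, an alkylzinc iodide and Pd(0)–NHC at room temperature in aprotic medium. Ring atoms are numbered O1, O2, C3–C6; Cα is C2 of the propanoate; side-chain carbons are primed.

**Route**

Step 1
Reactants: 1 geraniol
Product: 2 [(2S,3S)-3-methyl-3-(4-methylpent-3-en-1-yl)oxiran-2-yl]methanol
Conditions: Ti(OiPr)4 (5 mol%), L-(+)-diethyl tartrate (7 mol%), anhydrous t-BuOOH (2 equiv), 4 Å MS, CH2Cl2, −20 °C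
Reagents that add atoms: tert-butyl hydroperoxide CC(C)(C)OO
Why: Sharpless asymmetric epoxidation of the allylic alcohol with the L-(+)-tartrate catalyst should give the (2S,3S)-epoxide and leave the remote trisubstituted alkene alone; C3 of 2 is the future ring carbon C6.

Step 2
Reactants: 2 [(2S,3S)-3-methyl-3-(4-methylpent-3-en-1-yl)oxiran-2-yl]methanol
Product: 3 (3S)-3,7-dimethyloct-6-ene-1,3-diol
Conditions: Red-Al (1.5 equiv), THF, 0 °C → rt; aq. Rochelle salt
Reagents that add atoms: none
Why: hydroxyl-directed hydride delivery to C2 (regioselective reductive opening of a 2,3-epoxy alcohol) should give the 1,3-diol, and the tertiary C–O bond is not touched, so its configuration is kept.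

Step 3
Reactants: 3 (3S)-3,7-dimethyloct-6-ene-1,3-diol
Product: 5 (2S)-2-methyl-2-(4-methylpent-3-en-1-yl)oxetane, via monotosylate 4 (not isolated)
Conditions: n-BuLi (1.0 equiv), THF, 0 °C; TsCl (1.0 equiv), 0 °C → rt; n-BuLi (1.05 equiv), 0 → 60 °C
Reagents that add atoms: none
Why: selective sulfonylation of the primary alkoxide followed by 4-exo-tet Williamson closure by the tertiary alkoxide (oxetane synthesis from a 1,3-diol monosulfonate) should give the oxetane with retention, because the tertiary carbon is not a reacting centre.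

Step 4
Reactants: 5 (2S)-2-methyl-2-(4-methylpent-3-en-1-yl)oxetane
Product: 6 3-[(2S)-2-methyloxetan-2-yl]propanal
Conditions: O3, CH2Cl2, −78 °C; Me2S, −78 °C → rt
Reagents that add atoms: ozone [O-][O+]=O
Why: ozonolysis with reductive work-up cleaves the only C=C bond of 5, and the oxetane is inert to ozone and dimethyl sulfide.

Step 5
Reactants: 6 3-[(2S)-2-methyloxetan-2-yl]propanal
Product: 7 (3R,4R)-3-methyl-6-[(2S)-2-methyloxetan-2-yl]hex-1-en-4-ol
Conditions: cis-2-butene, KOt-Bu, n-BuLi, THF, −78 → −45 °C; (−)-Ipc2BOMe [from (+)-α-pinene], −78 °C; BF3·OEt2, then 6, −78 °C; NaOH, H2O2, rt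
Reagents that add atoms: cis-2-butene C/C=C\C
Why: Brown asymmetric crotylboration through a closed chair transition state should give the syn product from the (Z)-crotyl group, with the isopinocampheyl groups derived from (+)-α-pinene directing attack to the aldehyde Si face, which sets the (4R) carbinol and the (3R) methyl centre under reagent control.

Step 6
Reactants: 7 (3R,4R)-3-methyl-6-[(2S)-2-methyloxetan-2-yl]hex-1-en-4-ol
Product: 8 (3R,4R)-3-methyl-6-[(2S)-2-methyloxetan-2-yl]hex-1-en-4-yl methanesulfonate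
Conditions: MsCl, Et3N, CH2Cl2, 0 °C
Reagents that add atoms: methanesulfonyl chloride CS(=O)(=O)Cl
Why: O-sulfonylation of the secondary alcohol proceeds with retention and turns C3–O into a leaving group without touching the oxetane or the vinyl group.

Step 7
Reactants: 8 (3R,4R)-3-methyl-6-[(2S)-2-methyloxetan-2-yl]hex-1-en-4-yl methanesulfonate
Product: 9 (3R,6R,7R)-3-hydroperoxy-1-hydroxy-3,7-dimethylnon-8-en-6-yl methanesulfonate
Conditions: anhydrous H2O2 in Et2O (10 equiv), TMSOTf (0.2 equiv), −78 → 0 °C
Reagents that add atoms: hydrogen peroxide OO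
Why: the Lewis acid-activated 2,2-disubstituted oxetane should be opened by H2O2 at the tertiary carbon with inversion (perhydrolysis of oxetanes to 3-hydroperoxyalkan-1-ols), turning the (S)-C–O centre into the (R)-C–OOH centre that is the final C6 configuration, while the mesylate and vinyl group are inert.

Step 8
Reactants: 9 (3R,6R,7R)-3-hydroperoxy-1-hydroxy-3,7-dimethylnon-8-en-6-yl methanesulfonate
Product: 10 2-[(3R,6S)-6-[(2R)-but-3-en-2-yl]-3-methyl-1,2-dioxan-3-yl]ethan-1-ol
Conditions: CsOH·H2O (1.1 equiv), DMF, 0 °C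
Reagents that add atoms: none
Why: the hydroperoxide is far more acidic than the primary alcohol, and its anion should close the 1,2-dioxane by 6-exo-tet intramolecular SN2 alkylation at the secondary mesylate with inversion, which sets the final C3 configuration anti to the Cα methyl group.

Step 9
Reactants: 10 2-[(3R,6S)-6-[(2R)-but-3-en-2-yl]-3-methyl-1,2-dioxan-3-yl]ethan-1-ol
Product: 12 (2S)-2-[(3S,6R)-6-(2-hydroxyethyl)-6-methyl-1,2-dioxan-3-yl]propanoic acid, via hydroxy aldehyde 11 (not isolated)
Conditions: O3, CH2Cl2, −78 °C; Me2S, −78 → 0 °C; evaporate; NaClO2, NaH2PO4, 2-methyl-2-butene, t-BuOH/H2O, 0 °C → rt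
Reagents that add atoms: ozone [O-][O+]=O; sodium chlorite [Na+].[O-]Cl=O
Why: ozonolysis of the terminal vinyl group and Pinnick oxidation of the crude β-peroxy aldehyde under buffered, base-free conditions should give the acid without epimerisation at Cα or β-elimination of the peroxide, and the dialkyl peroxide and primary alcohol are inert to ozone, dimethyl sulfide and chlorite.

Step 10
Reactants: 12 (2S)-2-[(3S,6R)-6-(2-hydroxyethyl)-6-methyl-1,2-dioxan-3-yl]propanoic acid
Product: 13 methyl (2S)-2-[(3S,6R)-6-(2-hydroxyethyl)-6-methyl-1,2-dioxan-3-yl]propanoate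
Conditions: TMSCHN2 (2 M in hexanes), toluene/MeOH (4:1), 0 °C
Reagents that add atoms: trimethylsilyldiazomethane C[Si](C)(C)C=[N+]=[N-]
Why: O-methylation of the carboxylic acid by the diazoalkane is neutral and selective over the primary alcohol, and masks the acidic proton for the organozinc step.

Step 11
Reactants: 13 methyl (2S)-2-[(3S,6R)-6-(2-hydroxyethyl)-6-methyl-1,2-dioxan-3-yl]propanoate
Product: 14 methyl (2S)-2-[(3S,6R)-6-(2-iodoethyl)-6-methyl-1,2-dioxan-3-yl]propanoate
Conditions: PPh3, I2, imidazole (premixed), CH2Cl2, 0 °C; then 13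
Reagents that add atoms: iodine II
Why: Appel-type iodination of the primary alcohol by preformed iodophosphonium salt should give the iodide, with no free phosphine left to attack the hindered O–O bond.

Step 12
Reactants: 15 (5E)-6,10-dimethylundeca-5,9-dien-2-one (geranylacetone)
Product: 17 (5E)-6,10-dimethylundeca-5,9-dien-1-yne, via enol phosphate 16 (not isolated)
Conditions: LDA (1.05 equiv), THF, −78 °C; ClP(O)(OEt)2, −78 °C → rt; LDA (2.3 equiv), −78 °C → rt; aq. NH4Cl
Reagents that add atoms: none
Why: kinetic enolisation on the methyl side, O-phosphorylation and base-induced elimination of the enol phosphate (methyl ketone to terminal alkyne conversion) should give the enyne with the 5E alkene untouched.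

Step 13
Reactants: 17 (5E)-6,10-dimethylundeca-5,9-dien-1-yne
Product: 19 (1E,5E)-1-iodo-2,6,10-trimethylundeca-1,5,9-triene, via alkenylalane 18 (not isolated)
Conditions: Me3Al (2 equiv), Cp2ZrCl2 (0.25 equiv), CH2Cl2, 0 °C → rt; I2, THF, −30 → 0 °C
Reagents that add atoms: trimethylaluminium C[Al](C)C; iodine II
Why: Negishi zirconium-catalysed carboalumination adds methyl and aluminium syn across the terminal alkyne with aluminium on the terminal carbon, and iodinolysis with retention should give the (E)-alkenyl iodide.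

Step 14
Reactants: 14 methyl (2S)-2-[(3S,6R)-6-(2-iodoethyl)-6-methyl-1,2-dioxan-3-yl]propanoate; 19 (1E,5E)-1-iodo-2,6,10-trimethylundeca-1,5,9-triene
Product: 21 methyl (2S)-2-[(3S,6S)-6-methyl-6-[(3E,7E)-4,8,12-trimethyltrideca-3,7,11-trien-1-yl]-1,2-dioxan-3-yl]propanoate, via alkylzinc iodide 20 (not isolated)
Conditions: Zn dust (activated with 1,2-dibromoethane and TMSCl), LiCl, THF, 25 °C; decant from Zn; 19, Pd-PEPPSI-IPr (3 mol%), THF/NMP (2:1), rt
Reagents that add atoms: none
Why: LiCl-assisted insertion of zinc into the primary C–I bond of 14 reverses the polarity of C2' (both termini were made as iodides), and the alkylzinc iodide 20 then enters a Pd(0)/Pd(II) cycle of oxidative addition into the C(sp2)–I bond of 19 with retention, transmetalation, and a reductive elimination that the bulky NHC ligand should make faster than β-hydride elimination. The closest known reaction type is the Negishi coupling of functionalised primary alkylzinc halides with alkenyl iodides. No ring is closed and no stereocentre is formed; the 3'E geometry is carried over from 19, and C3, C6 and Cα are untouched (the C6 descriptor changes from R to S only because the CIP priorities of its substituents change). The step needs chemoselectivity for C–I over the O1–O2 bond and the β-peroxy ester: the zinc-bearing carbon is γ to O1 so no β-elimination is open, the tetra-alkyl peroxide is a poor electron acceptor in aprotic THF, the catalyst is phosphine-free, and no base is present that could cause retro-oxa-Michael ring opening or Cα epimerisation. It also needs cross-coupling over homocoupling, which forming 20 completely and decanting it from excess zinc before adding 19 and the catalyst should secure.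

Step 15
Reactants: 21 methyl (2S)-2-[(3S,6S)-6-methyl-6-[(3E,7E)-4,8,12-trimethyltrideca-3,7,11-trien-1-yl]-1,2-dioxan-3-yl]propanoate
Product: 22 (2S)-2-[(3S,6S)-6-methyl-6-[(3E,7E)-4,8,12-trimethyltrideca-3,7,11-trien-1-yl]-1,2-dioxan-3-yl]propanoic acid
Conditions: LiOH (3 equiv), THF/MeOH/H2O, 0 °C → rt; 1 M HCl to pH 3, 0 °C
Reagents that add atoms: lithium hydroxide [Li+].[OH-]
Why: saponification of the methyl ester by acyl attack of hydroxide is faster than α-deprotonation, so the β-peroxy acid should be released without ring opening or epimerisation at Cα.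

**Compound list**

1 | geraniol, (2E)-3,7-dimethylocta-2,6-dien-1-ol | CC(C)=CCC/C(C)=C/CO | starting material
2 | [(2S,3S)-3-methyl-3-(4-methylpent-3-en-1-yl)oxiran-2-yl]methanol | OC[C@@H]1O[C@@]1(C)CCC=C(C)C | intermediate
3 | (3S)-3,7-dimethyloct-6-ene-1,3-diol | OCC[C@](O)(C)CCC=C(C)C | intermediate
4 | (3S)-3-hydroxy-3,7-dimethyloct-6-en-1-yl 4-methylbenzenesulfonate | Cc1ccc(cc1)S(=O)(=O)OCC[C@](O)(C)CCC=C(C)C | intermediate
5 | (2S)-2-methyl-2-(4-methylpent-3-en-1-yl)oxetane | O1CC[C@]1(C)CCC=C(C)C | intermediate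
6 | 3-[(2S)-2-methyloxetan-2-yl]propanal | O1CC[C@]1(C)CCC=O | intermediate
7 | (3R,4R)-3-methyl-6-[(2S)-2-methyloxetan-2-yl]hex-1-en-4-ol | O1CC[C@]1(C)CC[C@H]([C@H](C)C=C)O | intermediate
8 | (3R,4R)-3-methyl-6-[(2S)-2-methyloxetan-2-yl]hex-1-en-4-yl methanesulfonate | O1CC[C@]1(C)CC[C@H]([C@H](C)C=C)OS(C)(=O)=O | intermediate
9 | (3R,6R,7R)-3-hydroperoxy-1-hydroxy-3,7-dimethylnon-8-en-6-yl methanesulfonate | OCC[C@@](OO)(C)CC[C@H]([C@H](C)C=C)OS(C)(=O)=O | intermediate
10 | 2-[(3R,6S)-6-[(2R)-but-3-en-2-yl]-3-methyl-1,2-dioxan-3-yl]ethan-1-ol | OCC[C@@]1(C)CC[C@@H]([C@H](C)C=C)OO1 | intermediate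
11 | (2S)-2-[(3S,6R)-6-(2-hydroxyethyl)-6-methyl-1,2-dioxan-3-yl]propanal | OCC[C@@]1(C)CC[C@@H]([C@H](C)C=O)OO1 | intermediate
12 | (2S)-2-[(3S,6R)-6-(2-hydroxyethyl)-6-methyl-1,2-dioxan-3-yl]propanoic acid | OCC[C@@]1(C)CC[C@@H]([C@H](C)C(=O)O)OO1 | intermediate
13 | methyl (2S)-2-[(3S,6R)-6-(2-hydroxyethyl)-6-methyl-1,2-dioxan-3-yl]propanoate | OCC[C@@]1(C)CC[C@@H]([C@H](C)C(=O)OC)OO1 | intermediate
14 | methyl (2S)-2-[(3S,6R)-6-(2-iodoethyl)-6-methyl-1,2-dioxan-3-yl]propanoate | ICC[C@@]1(C)CC[C@@H]([C@H](C)C(=O)OC)OO1 | intermediate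
15 | (5E)-6,10-dimethylundeca-5,9-dien-2-one (geranylacetone) | CC(C)=CCC/C(C)=C/CCC(C)=O | starting material
16 | diethyl (5E)-6,10-dimethylundeca-1,5,9-trien-2-yl phosphate | CC(C)=CCC/C(C)=C/CCC(=C)OP(=O)(OCC)OCC | intermediate
17 | (5E)-6,10-dimethylundeca-5,9-dien-1-yne | CC(C)=CCC/C(C)=C/CCC#C | intermediate
18 | dimethyl[(1E,5E)-2,6,10-trimethylundeca-1,5,9-trien-1-yl]alumane | CC(C)=CCC/C(C)=C/CC/C(C)=C/[Al](C)C | intermediate
19 | (1E,5E)-1-iodo-2,6,10-trimethylundeca-1,5,9-triene | CC(C)=CCC/C(C)=C/CC/C(C)=C/I | intermediate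
20 | 2-[(3S,6R)-3-[(2S)-1-methoxy-1-oxopropan-2-yl]-6-methyl-1,2-dioxan-6-yl]ethylzinc iodide | I[Zn]CC[C@@]1(C)CC[C@@H]([C@H](C)C(=O)OC)OO1 | intermediate
21 | methyl (2S)-2-[(3S,6S)-6-methyl-6-[(3E,7E)-4,8,12-trimethyltrideca-3,7,11-trien-1-yl]-1,2-dioxan-3-yl]propanoate | CC(C)=CCC/C(C)=C/CC/C(C)=C/CC[C@@]1(C)CC[C@@H]([C@H](C)C(=O)OC)OO1 | intermediate
22 | (2S)-2-[(3S,6S)-6-methyl-6-[(3E,7E)-4,8,12-trimethyltrideca-3,7,11-trien-1-yl]-1,2-dioxan-3-yl]propanoic acid | CC(C)=CCC/C(C)=C/CC/C(C)=C/CC[C@@]1(C)CC[C@@H]([C@H](C)C(=O)O)OO1 | target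

**Step count**

Total: 15 steps. Longest linear sequence: 13 steps (steps 1–11, 14, 15).

**Steps most likely to fail**

Step 14. Reductive cleavage of the O1–O2 bond during zinc insertion, or protodezincation and β-hydride elimination before transmetalation, may erode the coupling. The fallback reverses the roles of the two iodides so that no zinc metal meets the peroxide. Setting out from 19, iodine–lithium exchange (t-BuLi, Et2O, −78 °C) and transmetalation with ZnCl2 would give [(1E,5E)-2,6,10-trimethylundeca-1,5,9-trien-1-yl]zinc chloride F1. F1 would be coupled with alkyl iodide 14 under Negishi conditions for unactivated primary alkyl iodides (Pd2(dba)3, PCyp3, N-methylimidazole, THF/NMP, 60–80 °C), coming back to the route at 21.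

Step 7. Ionisation of the activated oxetane ahead of peroxide attack may lead to E1 elimination and partial loss of configuration at the future C6. The fallback forms the two C–O bonds in the reverse order, so that the tertiary centre is attacked intramolecularly. Setting out from mesylate 8, SN2 displacement with 2-methoxyprop-2-yl hydroperoxide (CsOH, DMF, 0 °C → rt, inversion at C3) would give the peroxyketal (2S)-2-[(3S,4R)-3-[(2-methoxypropan-2-yl)peroxy]-4-methylhex-5-en-1-yl]-2-methyloxetane F2. Mild acid (AcOH/THF/H2O) would free the hydroperoxide (2S)-2-[(3S,4R)-3-hydroperoxy-4-methylhex-5-en-1-yl]-2-methyloxetane F3. F3 would close by Lewis acid-promoted 6-exo opening of the oxetane at its tertiary carbon (cat. TMSOTf, CH2Cl2, −78 → 0 °C, inversion at C6), coming back at 10. This also bypasses the base-mediated closure of step 8, where E2 loss of the mesylate toward the allylic Cα–H could compete.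

Step 5. Lewis acid-induced opening of the oxetane by BF3·OEt2 during the crotylboration, or insufficient reagent control on the unbranched aldehyde, may lower yield and facial selectivity. The fallback builds the same two centres by an Evans syn-aldol reaction, in which the boron Lewis acid is bound in the enolate. Setting out from 6:
- (4S)-4-benzyl-3-propanoyl-1,3-oxazolidin-2-one, Bu2BOTf, i-Pr2NEt, CH2Cl2, −78 → 0 °C would give the aldol adduct (4S)-4-benzyl-3-[(2S,3R)-3-hydroxy-2-methyl-5-[(2S)-2-methyloxetan-2-yl]pentanoyl]-1,3-oxazolidin-2-one F4.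
- TESCl and imidazole would give the silyl ether (4S)-4-benzyl-3-[(2S,3R)-2-methyl-5-[(2S)-2-methyloxetan-2-yl]-3-(triethylsilyloxy)pentanoyl]-1,3-oxazolidin-2-one F5.
- LiBH4 (Et2O, MeOH) would remove the auxiliary to give (2R,3R)-2-methyl-5-[(2S)-2-methyloxetan-2-yl]-3-(triethylsilyloxy)pentan-1-ol F6.
- Dess–Martin periodinane would give (2S,3R)-2-methyl-5-[(2S)-2-methyloxetan-2-yl]-3-(triethylsilyloxy)pentanal F7.
- Wittig methylenation (Ph3P=CH2, THF) would give triethyl{[(3R,4R)-3-methyl-6-[(2S)-2-methyloxetan-2-yl]hex-1-en-4-yl]oxy}silane F8.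
- TBAF would remove the silyl group and return to the route at 7.

**Further compounds**

F1 | step 14 | [(1E,5E)-2,6,10-trimethylundeca-1,5,9-trien-1-yl]zinc chloride | CC(C)=CCC/C(C)=C/CC/C(C)=C/[Zn]Cl
F2 | step 7 | (2S)-2-[(3S,4R)-3-[(2-methoxypropan-2-yl)peroxy]-4-methylhex-5-en-1-yl]-2-methyloxetane | O1CC[C@]1(C)CC[C@@H]([C@H](C)C=C)OOC(C)(C)OC
F3 | step 7 | (2S)-2-[(3S,4R)-3-hydroperoxy-4-methylhex-5-en-1-yl]-2-methyloxetane | O1CC[C@]1(C)CC[C@@H]([C@H](C)C=C)OO
F4 | step 5 | (4S)-4-benzyl-3-[(2S,3R)-3-hydroxy-2-methyl-5-[(2S)-2-methyloxetan-2-yl]pentanoyl]-1,3-oxazolidin-2-one | O1CC[C@]1(C)CC[C@H]([C@H](C)C(=O)N2[C@@H](Cc3ccccc3)COC2=O)O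
F5 | step 5 | (4S)-4-benzyl-3-[(2S,3R)-2-methyl-5-[(2S)-2-methyloxetan-2-yl]-3-(triethylsilyloxy)pentanoyl]-1,3-oxazolidin-2-one | O1CC[C@]1(C)CC[C@H]([C@H](C)C(=O)N2[C@@H](Cc3ccccc3)COC2=O)O[Si](CC)(CC)CC
F6 | step 5 | (2R,3R)-2-methyl-5-[(2S)-2-methyloxetan-2-yl]-3-(triethylsilyloxy)pentan-1-ol | O1CC[C@]1(C)CC[C@H]([C@H](C)CO)O[Si](CC)(CC)CC
F7 | step 5 | (2S,3R)-2-methyl-5-[(2S)-2-methyloxetan-2-yl]-3-(triethylsilyloxy)pentanal | O1CC[C@]1(C)CC[C@H]([C@H](C)C=O)O[Si](CC)(CC)CC
F8 | step 5 | triethyl{[(3R,4R)-3-methyl-6-[(2S)-2-methyloxetan-2-yl]hex-1-en-4-yl]oxy}silane | O1CC[C@]1(C)CC[C@H]([C@H](C)C=C)O[Si](CC)(CC)CC
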